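All runs were generated by integration with constants of no real substance; noise was put on by code.

Count the Z.

the same everywhere: X 17 mM

| charge | Z | remark | time |
|---|---|---|---|
| Wednesday's | 12 mM | run made earlier |  |
| Saturday's | 19 mM | run made earlier |  |
| delta | 14.0 mM |  | 4.0 h |
| alpha | 18.0 mM |  | 4.0 h |
| eta | 23.0 mM |  | 4.0 h |

- Wednesday's (time / min: X / %, G / %): 6.00: 96.6, 3.3; 20.0: 88.8, 10.7; 30.0: 85.6, 13.6; 50.0: 77.8, 17.8; 80.0: 70.5, 20.0; 90.0: 68.2, 21.9; 120: 63.3, 21.0
- Saturday's (time / min: X / %, G / %): 6.00: 94.4, 5.0; 20.0: 82.9, 15.5; 30.0: 76.9, 20.3; 50.0: 67.1, 26.3; 80.0: 56.8, 31.6; 90.0: 54.0, 31.9; 120: 47.0, 33.9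

(readings scatter by 0.5 percentage points)



1. part of the X that has reacted at the end, delta
2. part of the X that has reacted at the end, alpha
3. part of the X that has reacted at the end, eta
4. what raising the concentration of Z from its lowest to its highest value here does to the part of the X that has reacted (changes below 5 percentage points count as none) (no change / it falls / it rises)

Nobody read [Z], so you have to get it by dividing one rate by another. Suppose, as my own guess, that G is lost by meeting X, one X with each G. The shortfall of [X] + [G] against the charge then grows at twice that rate.

The first way uses the clock. In Saturday's run the shortfall grows by 12 percentage points between 50.0 min and 120 min, with mean [G] at 5.12 mM. That gives a constant of 3.06 × 10⁻⁴ /mM/min for G's loss, and this reckoning needs no [Z]. The X left at 20.0 min gives 4.94 × 10⁻⁴ /mM/min for G's making. Their ratio, the selectivity factor, reads 0.620.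

The second way has no clock. Over the same window Saturday's run gains 0.378 of G per X lost, so G is used at 0.451 of the rate it is made, and that ratio equals the factor times [G]/[Z]. By then about 6.21 mM of G has been made. If each G had cost one Z, the factor would read 1.13.

The two ways part, and the second is the one that cheats, since its [Z] was assumed. Taking the first factor, [Z] stood near 7.03 mM, so the Z price, the Z spent per G made, is 1.93.

If each G made can also take one more X, the price sets a ceiling on the X reacted: 85.4 % for delta, 110 % for alpha and 140 % for eta.

The forecast gives 54 %, 65 % and 75 %, and says it rises, adding “If G also consumes Z, the values would be somewhat lower”.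

The flasks give 54.5 %, 65.6 % and 76.6 %: it rises, by 22 points.

    X + Z → J + G (k = 33.0 /M/h)
    Z + J ⇌ E, settled at all times (K = 6.10 × 10⁵ /M)
    X + G → L (k = 18.0 /M/h)

The scheme spends two Z per G made, one in the first step and one binding J into E. Eta's answer has moved by 5 points with Z at 20.6 mM or 25.9 mM. Ten times the time still moves them: delta reaches 82.3 % at 40.0 h, alpha 95.8 % at 40.0 h and eta 99.8 % at 40.0 h. Delta then stands just under its ceiling, with 0.209 % of its Z free and 17.7 % of its X left at 40.0 h, so Z is the limiting reagent there. Eta, whose ceiling stands above 100 %, keeps 2.68 % of its Z free and 0.187 % of its X at 40.0 h.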